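A small charge of free catalyst stands against large charges in both runs: larch holds 1 mM of it beside 0.20 M of starting material.

common to all: starting material 0.20 M

|  | second substrate | reagent | free catalyst | temperature | remark | time |
|---|---|---|---|---|---|---|
| larch | 0.20 M | 0.21 M | 1 mM | 0 °C | the very flask that is asked about, followed so far |  |
| maple | 0.13 M | 0.21 M | 1 mM | −15 °C | run made earlier |  |
| flask | 0.200 M | 0.210 M | 1.0 mM | 0 °C |  | 40 h |

- larch (time / h: target / %): 2.00: 10.7; 3.00: 11.7; 4.00: 12.1; 6.00: 11.6; 10.0: 12.7; 15.0: 11.6; 25.0: 12.7
- maple (time / h: target / %): 0.200: 4.2; 0.667: 6.3; 1.00: 9.5; 2.00: 10.5; 3.00: 10.5; 4.00: 10.9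

(standard deviation of a reading: 1 percentage point)

- removed target is counted in
- the earlier runs were read with a standard deviation of 1 percentage point
- additions bring no volume worth counting

- north-east: at 40 h raise the temperature by 15 K, then wait 12 h
- west: at 40 h add reagent, 100 % of the amount charged, then wait 12 h
- east: at 40 h take out 90 % of the target then present, then wait 12 h
- south-west: at 40 h add free catalyst, 50.0 % of the amount charged, then wait 12 h
- south: change nothing and wait 12 h more

* target, in percent of the starting material first charged, at 40 h
* the remedy with the largest gain of target, or "none" below 2 percentage points (north-east / west / east / south-west / south / none)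
* target present, with what was taken out counted in, in percent of the starting material first charged, after east
* target present, with what was taken out counted in, in percent of the starting material first charged, after south

From 3.00 h on, the larch readings lie flat, with a mean of 12.1 %. I fold this into one number, N = c(target)/c(free catalyst charged). For larch, N = 24.1, the target made per free catalyst charged, the turnover number counted in target. I read it as a quota: each free catalyst charged yields about N of target and then stops.

Is one number enough? The maple run, at −15 °C with 0.13 M of second substrate against 0.20 M, levels at 10.6 %, so its N reads 21.3. That yield lies 1.5 percentage points lower, with 1 point on a reading, so N holds roughly across the two runs, and I commit to it.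

Larch then stands at 12.1 % at 40 h and after south. Removing target, adding reagent or warming leaves the quota as it is, so I expect the same figure after east and no gain from these. Fresh catalyst buys N more of target per catalyst added, a gain of 6 points, above the margin of 2 points, so I choose south-west.

The forecast, saying “I favour equilibrium”, gives 12.1 % now, 12.1 % after south and 20.5 % after east, and names east where I name south-west.

The flask gives 11.9 % now, 11.9 % after south, 11.9 % after east, and south-west as the best remedy.

    starting material + free catalyst ⇌ catalyst intermediate A (K = 3.50 L mol⁻¹, k = 0.580 L mol⁻¹ s⁻¹, Ea = 47.0 kJ mol⁻¹, ΔH = 30.0 kJ mol⁻¹)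
    reagent + catalyst intermediate A → free catalyst + target (k = 1.40 L mol⁻¹ s⁻¹, Ea = 43.0 kJ mol⁻¹)
    reagent + catalyst intermediate B → free catalyst + second product (k = 1.30 L mol⁻¹ s⁻¹, Ea = 56.0 kJ mol⁻¹)
    second substrate + free catalyst ⇌ catalyst intermediate B (K = 5.20 L mol⁻¹, k = 45.0 L mol⁻¹ s⁻¹, Ea = 41.0 kJ mol⁻¹, ΔH = 18.0 kJ mol⁻¹)
    reagent + free catalyst → spent catalyst (k = 0.0180 L mol⁻¹ s⁻¹, Ea = 61.0 kJ mol⁻¹)
    reagent ⇌ dormant form (K = 1.50, k = 2.30 × 10⁻⁴ s⁻¹, Ea = 79.0 kJ mol⁻¹, ΔH = −17.0 kJ mol⁻¹)
    (constants at 0 °C)

At 40.0 h the flask holds spent catalyst at 100 % of the catalyst charged, with starting material still at 88.1 % and reagent at 23.6 % of their charges. Against my 6 points from N, the added catalyst gains 8.8 points, so N points to the right remedy but reckons its gain too low.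

A neighbour of this flask, charged with 6.0 × 10⁻⁴ M of free catalyst, should reach 7.24 % by N. The computed neighbour gives 6.86 %.

(The readings come from a simulation for substances that don't exist, noise included.)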